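Ring B of the target carries the C6 oxygen and the C8=C9 alkene on either side of the C7 methylene. This homoallylic pattern is traced back to a trans-hydrindane in which C7 is the methylene of a cyclopropane spanning C6 and C8, with a silyloxy group on C6 and a mesylate on C9. Fluoride unmasks the C6 oxygen, which expels the mesylate through the internal C6–C8 bond: in one operation the six-membered ring grows into ring B, the C6 ketone appears and the alkene is fixed at C8=C9. The ring-A stereocentres (C1, C2, C4, C5), assembled beforehand on a cyclopentane from (R)-4-silyloxycyclopentenone, pass through untouched.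

Key step: step 16

Remark on numbering: target numbering is used throughout, also for monocyclic intermediates (C1 methyl-bearing ring-fusion carbon, C2 angeloyloxy carbon, C3 CH2, C4 isopropyl carbinol carbon, C5 ring-fusion CH, C6 anisoyloxy carbon, C7 CH2, C8 methyl-bearing alkene carbon, C9 alkene CH, C10 CH2; ring A = C1–C5, ring B = C1 and C5–C10). β is the face of the C1 methyl group.

Remark on the chemistry: (R)-4-[(tert-butyldimethylsilyl)oxy]cyclopent-2-en-1-one is taken as the commercial chiral starting material. The fragmentation precursor is designed with C7 α and the C9 mesylate α (pseudo-equatorial, cis to C7), a labile trimethylsilyl ether on C4 and a robust triisopropylsilyl ether on C2, so that the fluoride of the key step also frees the C4 hydroxyl that directs the next reduction.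

Step 1
Reactants: 1 (R)-4-[(tert-butyldimethylsilyl)oxy]cyclopent-2-en-1-one
Product: 2 (R)-4-[(tert-butyldimethylsilyl)oxy]-2-iodocyclopent-2-en-1-one
Conditions: I2, pyridine, CH2Cl2, 0 °C → rt
Reagents that add atoms: iodine, [I][I]
Why: α-Iodination of the enone by conjugate addition of pyridine, iodination of the enolate and elimination (Baylis–Hillman-type sequence) should give the 2-iodoenone and leave the C4 stereocentre untouched.

Step 2
Reactants: 2 (R)-4-[(tert-butyldimethylsilyl)oxy]-2-iodocyclopent-2-en-1-one; 3 tetramethylstannane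
Product: 4 (R)-4-[(tert-butyldimethylsilyl)oxy]-2-methylcyclopent-2-en-1-one
Conditions: Pd2(dba)3, AsPh3, CuI, NMP, 60 °C
Reagents that add atoms: none
Why: Stille coupling under neutral conditions should install the C1 methyl group without base-induced loss of the β-silyloxy group.

Step 3
Reactants: 4 (R)-4-[(tert-butyldimethylsilyl)oxy]-2-methylcyclopent-2-en-1-one; 5 2-bromobut-1-ene; 6 allyl iodide
Product: 8 (2R,3R,4R)-2-allyl-3-(but-1-en-2-yl)-4-[(tert-butyldimethylsilyl)oxy]-2-methylcyclopentan-1-one, via bromomagnesium enolate 7 (not isolated)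
Conditions: Mg, THF (5 → Grignard reagent); CuBr·SMe2 (20 mol %), THF, −78 °C; then 6, HMPA, −78 → −20 °C
Reagents that add atoms: none
Why: Copper-catalysed conjugate addition of the alkenyl Grignard reagent should occur anti to the C4 silyloxy group and set C5, and allylation of the enolate anti to the new C5 substituent should set the quaternary C1, as in prostaglandin-type three-component couplings.

Step 4
Reactants: 8 (2R,3R,4R)-2-allyl-3-(but-1-en-2-yl)-4-[(tert-butyldimethylsilyl)oxy]-2-methylcyclopentan-1-one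
Product: 9 (1R,2R,3R,4R)-2-allyl-3-(but-1-en-2-yl)-4-[(tert-butyldimethylsilyl)oxy]-2-methylcyclopentan-1-ol (C2 β-alcohol)
Conditions: (3aS)-1-methyl-3,3-diphenyltetrahydro-1H,3H-pyrrolo[1,2-c][1,3,2]oxazaborole (0.2 equiv), catecholborane, toluene, −78 → −40 °C
Reagents that add atoms: none
Why: Corey–Bakshi–Shibata reduction, in which the (S)-oxazaborolidine distinguishes the quaternary C1 from the C3 methylene, should deliver hydride to the α face and give the 2β alcohol (cis to the C1 methyl) under reagent control, while catecholborane leaves the terminal alkenes alone.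

Step 5
Reactants: 9 C2 β-alcohol
Product: 10 C2 β-triisopropylsilyl ether of 9 (C4 α-OTBS retained)
Conditions: iPr3SiOTf, 2,6-lutidine, CH2Cl2, 0 °C → rt
Reagents that add atoms: triisopropylsilyl trifluoromethanesulfonate, CC(C)[Si](OS(=O)(=O)C(F)(F)F)(C(C)C)C(C)C
Why: Silyl ether formation with the silyl triflate should cap the hindered C2 hydroxyl with a group robust enough for the acid, base and fluoride steps that follow.

Step 6
Reactants: 10 bis-silyl ether
Product: 11 cyclopentanol with free C4 α-hydroxyl (C2 β-OTIPS; C1 β-methyl α-allyl; C5 β-butenyl)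
Conditions: camphorsulfonic acid (cat.), MeOH/CH2Cl2, 0 °C
Reagents that add atoms: none
Why: Acid-catalysed methanolysis should remove the less hindered secondary tert-butyldimethylsilyl ether at C4 much faster than the neopentyl triisopropylsilyl ether at C2.

Step 7
Reactants: 11 C4 alcohol
Product: 12 C4 ketone (C2 β-OTIPS; C1 β-methyl α-allyl; C5 β-butenyl)
Conditions: Dess–Martin periodinane, NaHCO3, CH2Cl2, 0 °C → rt
Reagents that add atoms: none
Why: Dess–Martin oxidation under buffered conditions should give the C4 ketone without epimerising C5 or drawing the β,γ-alkene into conjugation.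

Step 8
Reactants: 12 C4 ketone; 13 isopropylmagnesium chloride
Product: 14 tertiary alcohol (C4 β-OH α-isopropyl; C2 β-OTIPS; C1 β-methyl α-allyl; C5 β-butenyl)
Conditions: CeCl3, THF, −78 °C
Reagents that add atoms: none
Why: Organocerium 1,2-addition (Imamoto conditions) suppresses enolisation and hydride transfer, and attack on the α face, anti to the adjacent C5 alkenyl group, should set C4 with the hydroxyl β and the isopropyl group α.

Step 9
Reactants: 14 tertiary alcohol
Product: 15 keto aldehyde (C5 β-propanoyl; C1 α-CH2CHO; C4 β-OH α-isopropyl; C2 β-OTIPS)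
Conditions: O3, CH2Cl2/MeOH, −78 °C; Me2S
Reagents that add atoms: ozone, [O-][O+]=O
Why: Ozonolysis with reductive work-up should cleave both terminal alkenes at once and unveil the C6 ethyl ketone and the C9 aldehyde.

Step 10
Reactants: 15 keto aldehyde
Product: 16 trans-hydrindan-6-one (C8 β-methyl; C9 α-OH; C4 β-OH α-isopropyl; C2 β-OTIPS)
Conditions: K2CO3, MeOH, 0 °C
Reagents that add atoms: none
Why: Intramolecular aldol addition of the C8 enolate to the C9 aldehyde (6-enolendo-exo-trig) under equilibrating conditions should close the six-membered ring trans-fused, with the C8 methyl and C9 hydroxyl equatorial (C9–OH α, away from the axial C1 methyl) by thermodynamic control; both centres are erased later.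

Step 11
Reactants: 16 trans-hydrindan-6-one
Product: 17 C4,C9-bis(trimethylsilyl) ether of 16
Conditions: N-(trimethylsilyl)imidazole, CH2Cl2, rt
Reagents that add atoms: N-(trimethylsilyl)imidazole, C[Si](C)(C)n1ccnc1
Why: Silyl transfer from the N-silylimidazole should cap both hydroxyls without enolising the ketone, which blocks retro-aldol cleavage at C4 and elimination at C9 in the next step.

Step 12
Reactants: 17 bis(trimethylsilyl) ether
Product: 19 C6=C8 triethylsilyl enol ether (C9 α-OTMS; C4 β-OTMS; C2 β-OTIPS), via lithium enolate 18 (not isolated)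
Conditions: LiN(iPr)2, THF, −78 °C; Et3SiCl, Et3N, −78 → 0 °C
Reagents that add atoms: chlorotriethylsilane, CC[Si](Cl)(CC)CC
Why: Kinetic enolisation should take the axial C8 hydrogen and not the C5 hydrogen, which is screened by the cis C4 isopropyl group and two fully substituted neighbours (the C5=C6 enol ether is also the more strained isomer), and O-silylation of the enolate gives the C6=C8 silyl enol ether.

Step 13
Reactants: 19 silyl enol ether; 20 diiodomethane
Product: 21 trans-hydrindane with cis-fused 6β-triethylsiloxy cyclopropane (C6, C7, C8; C7 α; C8 β-methyl; C9 α-OTMS; C4 β-OTMS; C2 β-OTIPS)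
Conditions: Et2Zn, DME, CH2Cl2, −10 °C → rt
Reagents that add atoms: none
Why: Simmons–Smith cyclopropanation (Furukawa variant) of the electron-rich enol ether should take place on the α face, away from the axial C1 methyl, and give the cis-fused siloxycyclopropane with C7 α, on the same side as the C9 oxygen.

Step 14
Reactants: 21 siloxycyclopropane
Product: 22 C9 α-alcohol (C6 β-OTES cyclopropane; C4 β-OTMS; C2 β-OTIPS)
Conditions: K2CO3, MeOH, 0 °C
Reagents that add atoms: none
Why: Mild base-catalysed methanolysis should cleave the secondary trimethylsilyl ether at C9 and leave the hindered tertiary silyl ethers at C4 and C6 and the C2 ether in place.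

Step 15
Reactants: 22 C9 alcohol
Product: 23 C9 α-mesylate of the 6β-triethylsiloxy cyclopropane-fused trans-hydrindane (fragmentation precursor)
Conditions: MsCl, Et3N, CH2Cl2, −40 °C
Reagents that add atoms: methanesulfonyl chloride, CS(=O)(=O)Cl
Why: Sulfonylation of the only free hydroxyl should give the cyclopropylcarbinyl mesylate, which is kept cold and carried on crude.

Step 16
Reactants: 23 C9 α-mesylate
Product: 26 trans-fused hydroazulen-6-one with the C8=C9 alkene (C4 β-OH α-isopropyl; C2 β-OTIPS), via cyclopropanol 24 (not isolated), via silylated ketone 25 (not isolated)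
Conditions: Bu4NF (3 equiv), AcOH (1.5 equiv), THF, −40 °C → rt
Reagents that add atoms: none
Why: Fluoride removes the triethylsilyl group from the C6 oxygen, whose lone pair then pushes into the C6–C8 bond as the C9 mesylate departs, so that the C6 carbonyl and the C8=C9 alkene form together, and the same reagent then cleaves the C4 trimethylsilyl ether. The closest known reaction type is the oxygen-assisted cyclopropylcarbinyl (Grob-type) fragmentation of 1-siloxybicyclo[n.1.0]alkan-2-yl sulfonates to ring-enlarged β,γ-unsaturated ketones. Ring B is formed by enlargement and not by bond formation: cleavage of the bond shared by the six- and three-membered rings (the zero-atom bridge of the bicyclo[4.1.0]heptane unit) merges them into the seven-membered ring. No stereocentre is created; C6, C8 and C9 lose their stereogenicity, and C1, C2, C4 and C5, set earlier, are not touched, so the trans ring fusion is carried over. The step needs cleavage of the internal C6–C8 bond and not of the external C7–C8 bond, which is secured by the donor oxygen on C6 taking up the charge and by the pseudo-equatorial C9 mesylate lying cis to C7 and close to anti to the C6–C8 bond. Low temperature and the acetic acid buffer should keep the alkene out of conjugation and prevent retro-aldol opening of ring A in the β-hydroxy ketone.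

Step 17
Reactants: 26 hydroazulen-6-one
Product: 27 4β,6α-diol (C8=C9 alkene; C2 β-OTIPS)
Conditions: Me4NBH(OAc)3, MeCN/AcOH, −30 °C
Reagents that add atoms: none
Why: Hydroxyl-directed (Evans–Saksena) reduction, with hydride delivered from the boron ester of the β C4 hydroxyl to the carbonyl face turned toward C4, should give the 6α alcohol (4,6-anti diol).

Step 18
Reactants: 27 diol; 28 4-methoxybenzoyl chloride
Product: 29 C6 α-(4-methoxybenzoate) (C4 β-OH; C2 β-OTIPS)
Conditions: Et3N, DMAP, CH2Cl2, rt
Reagents that add atoms: none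
Why: DMAP-catalysed acylation should esterify the secondary C6 hydroxyl only, since the tertiary C4 hydroxyl is inert under these conditions.

Step 19
Reactants: 29 anisate
Product: 30 C2 β-alcohol (C6 α-anisate; C4 β-OH)
Conditions: HF·pyridine, pyridine, THF, 0 °C → rt
Reagents that add atoms: none
Why: Fluoride-mediated desilylation under non-basic conditions should free the C2 hydroxyl without ester migration or hydrolysis.

Step 20
Reactants: 30 C2 alcohol; 31 angelic acid
Product: 32 CNP0204191.1 (C2 β-angelate; C4 β-OH α-isopropyl; C6 α-(4-methoxybenzoate); C8=C9 alkene; trans ring fusion)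
Conditions: 2,4,6-trichlorobenzoyl chloride, Et3N, toluene, 80 °C
Reagents that add atoms: none
Why: Yamaguchi-type esterification through the mixed anhydride should acylate the secondary C2 hydroxyl without Z-to-E isomerisation of the angelate, the tertiary C4 hydroxyl staying free.

Compound list
1 | (R)-4-[(tert-butyldimethylsilyl)oxy]cyclopent-2-en-1-one | O=C1C[C@@H](O[Si](C)(C)C(C)(C)C)C=C1 | starting material
2 | (R)-4-[(tert-butyldimethylsilyl)oxy]-2-iodocyclopent-2-en-1-one | O=C1C[C@@H](O[Si](C)(C)C(C)(C)C)C=C1I | intermediate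
3 | tetramethylstannane | C[Sn](C)(C)C | starting material
4 | (R)-4-[(tert-butyldimethylsilyl)oxy]-2-methylcyclopent-2-en-1-one | O=C1C[C@@H](O[Si](C)(C)C(C)(C)C)C=C1C | intermediate
5 | 2-bromobut-1-ene | C=C(Br)CC | starting material
6 | allyl iodide (3-iodoprop-1-ene) | ICC=C | starting material
7 | bromomagnesium enolate (C1=C2) with C5 β-(but-1-en-2-yl) and C4 α-OTBS | Br[Mg]OC1=C(C)[C@@H](C(=C)CC)[C@H](O[Si](C)(C)C(C)(C)C)C1 | intermediate (not isolated)
8 | (2R,3R,4R)-2-allyl-3-(but-1-en-2-yl)-4-[(tert-butyldimethylsilyl)oxy]-2-methylcyclopentan-1-one | O=C1C[C@@H](O[Si](C)(C)C(C)(C)C)[C@H](C(=C)CC)[C@@]1(C)CC=C | intermediate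
9 | (1R,2R,3R,4R)-2-allyl-3-(but-1-en-2-yl)-4-[(tert-butyldimethylsilyl)oxy]-2-methylcyclopentan-1-ol (C2 β-OH) | O[C@@H]1C[C@@H](O[Si](C)(C)C(C)(C)C)[C@H](C(=C)CC)[C@@]1(C)CC=C | intermediate
10 | C2 β-triisopropylsilyl ether of 9 (C4 α-OTBS) | CC(C)[Si](C(C)C)(C(C)C)O[C@@H]1C[C@@H](O[Si](C)(C)C(C)(C)C)[C@H](C(=C)CC)[C@@]1(C)CC=C | intermediate
11 | C4 α-alcohol (C2 β-OTIPS; C1 β-methyl α-allyl; C5 β-butenyl) | CC(C)[Si](C(C)C)(C(C)C)O[C@@H]1C[C@@H](O)[C@H](C(=C)CC)[C@@]1(C)CC=C | intermediate
12 | C4 ketone (C2 β-OTIPS; C1 β-methyl α-allyl; C5 β-butenyl) | CC(C)[Si](C(C)C)(C(C)C)O[C@@H]1CC(=O)[C@H](C(=C)CC)[C@@]1(C)CC=C | intermediate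
13 | isopropylmagnesium chloride | CC(C)[Mg]Cl | starting material
14 | tertiary alcohol (C4 β-OH α-isopropyl; C2 β-OTIPS; C1 β-methyl α-allyl; C5 β-butenyl) | CC(C)[Si](C(C)C)(C(C)C)O[C@@H]1C[C@@](O)(C(C)C)[C@H](C(=C)CC)[C@@]1(C)CC=C | intermediate
15 | keto aldehyde (C5 β-propanoyl; C1 α-CH2CHO; C4 β-OH α-isopropyl; C2 β-OTIPS) | CC(C)[Si](C(C)C)(C(C)C)O[C@@H]1C[C@@](O)(C(C)C)[C@H](C(=O)CC)[C@@]1(C)CC=O | intermediate
16 | trans-hydrindan-6-one (C8 β-methyl; C9 α-OH; C4 β-OH α-isopropyl; C2 β-OTIPS) | CC(C)[Si](C(C)C)(C(C)C)O[C@@H]1C[C@@](O)(C(C)C)[C@@H]2C(=O)[C@H](C)[C@@H](O)C[C@]21C | intermediate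
17 | C4,C9-bis(trimethylsilyl) ether of 16 | CC(C)[Si](C(C)C)(C(C)C)O[C@@H]1C[C@@](O[Si](C)(C)C)(C(C)C)[C@@H]2C(=O)[C@H](C)[C@@H](O[Si](C)(C)C)C[C@]21C | intermediate
18 | lithium C6=C8 enolate of 17 | CC(C)[Si](C(C)C)(C(C)C)O[C@@H]1C[C@@](O[Si](C)(C)C)(C(C)C)[C@@H]2C(O[Li])=C(C)[C@@H](O[Si](C)(C)C)C[C@]21C | intermediate (not isolated)
19 | C6=C8 triethylsilyl enol ether (C9 α-OTMS; C4 β-OTMS; C2 β-OTIPS) | CC(C)[Si](C(C)C)(C(C)C)O[C@@H]1C[C@@](O[Si](C)(C)C)(C(C)C)[C@@H]2C(O[Si](CC)(CC)CC)=C(C)[C@@H](O[Si](C)(C)C)C[C@]21C | intermediate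
20 | diiodomethane | ICI | starting material
21 | trans-hydrindane with cis-fused cyclopropane (C6 β-OTES; C7 α; C8 β-methyl; C9 α-OTMS; C4 β-OTMS; C2 β-OTIPS) | CC(C)[Si](C(C)C)(C(C)C)O[C@@H]1C[C@@](O[Si](C)(C)C)(C(C)C)[C@@H]2[C@@]3(O[Si](CC)(CC)CC)C[C@@]3(C)[C@@H](O[Si](C)(C)C)C[C@]21C | intermediate
22 | C9 α-alcohol of 21 | CC(C)[Si](C(C)C)(C(C)C)O[C@@H]1C[C@@](O[Si](C)(C)C)(C(C)C)[C@@H]2[C@@]3(O[Si](CC)(CC)CC)C[C@@]3(C)[C@@H](O)C[C@]21C | intermediate
23 | C9 α-mesylate of 22 (fragmentation precursor) | CC(C)[Si](C(C)C)(C(C)C)O[C@@H]1C[C@@](O[Si](C)(C)C)(C(C)C)[C@@H]2[C@@]3(O[Si](CC)(CC)CC)C[C@@]3(C)[C@@H](OS(C)(=O)=O)C[C@]21C | intermediate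
24 | C6 cyclopropanol with C9 α-mesylate (C4 β-OTMS; C2 β-OTIPS) | CC(C)[Si](C(C)C)(C(C)C)O[C@@H]1C[C@@](O[Si](C)(C)C)(C(C)C)[C@@H]2[C@@]3(O)C[C@@]3(C)[C@@H](OS(C)(=O)=O)C[C@]21C | intermediate (not isolated)
25 | trans-fused hydroazulen-6-one with C8=C9 alkene and C4 β-OTMS (C2 β-OTIPS) | CC(C)[Si](C(C)C)(C(C)C)O[C@@H]1C[C@@](O[Si](C)(C)C)(C(C)C)[C@@H]2C(=O)CC(C)=CC[C@]21C | intermediate (not isolated)
26 | trans-fused hydroazulen-6-one with C8=C9 alkene (C4 β-OH α-isopropyl; C2 β-OTIPS) | CC(C)[Si](C(C)C)(C(C)C)O[C@@H]1C[C@@](O)(C(C)C)[C@@H]2C(=O)CC(C)=CC[C@]21C | intermediate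
27 | 4β,6α-diol (C2 β-OTIPS) | CC(C)[Si](C(C)C)(C(C)C)O[C@@H]1C[C@@](O)(C(C)C)[C@@H]2[C@@H](O)CC(C)=CC[C@]21C | intermediate
28 | 4-methoxybenzoyl chloride | COc1ccc(cc1)C(Cl)=O | starting material
29 | C6 α-(4-methoxybenzoate) (C4 β-OH; C2 β-OTIPS) | CC(C)[Si](C(C)C)(C(C)C)O[C@@H]1C[C@@](O)(C(C)C)[C@@H]2[C@@H](OC(=O)c3ccc(OC)cc3)CC(C)=CC[C@]21C | intermediate
30 | C2 β-alcohol (C6 α-anisate; C4 β-OH) | O[C@@H]1C[C@@](O)(C(C)C)[C@@H]2[C@@H](OC(=O)c3ccc(OC)cc3)CC(C)=CC[C@]21C | intermediate
31 | angelic acid ((Z)-2-methylbut-2-enoic acid) | C/C=C(/C)C(O)=O | starting material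
32 | CNP0204191.1 | C/C=C(/C)C(=O)O[C@@H]1C[C@@](O)(C(C)C)[C@@H]2[C@@H](OC(=O)c3ccc(OC)cc3)CC(C)=CC[C@]21C | target

Total step count: 20. Longest linear sequence: 20 steps (1 → 32).

Steps most likely to fail

Step 16. Ionisation at C9 may be assisted by the external C7–C8 bond instead of the internal one, giving cyclobutyl or ring-retained homoallyl products. After the ketone has formed, the alkene may drift into conjugation, or ring A may open by retro-aldol cleavage. The fallback is a radical ring opening that sets out from alcohol 22. Acylation with 1,1'-thiocarbonyldiimidazole gives the C9 imidazol-1-ylthiocarbonate F1. Bu3SnH and AIBN (slow addition, toluene, 90 °C) generate the C9 radical, which opens the cyclopropane toward the siloxy-stabilised C6 radical; hydrogen transfer then gives the ring-B triethylsilyl ether F2 (C6 epimers) with the C8=C9 alkene in place. Bu4NF removes the C6 and C4 silyl groups to give the diol F3 (C6 epimers), and Dess–Martin oxidation of its secondary hydroxyl returns to ketone 26.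

Step 12. Deprotonation may occur at C5 instead of C8, or the enolate may expel the C9 silyloxy group. The fallback needs no enolate regiochemistry and sets out from aldol 16. Dehydration (MsCl, Et3N, then DBU) gives the C8=C9 enone F4, and nucleophilic epoxidation (tBuOOH, DBU) from the α face gives the epoxy ketone F5. CH2(ZnI)2 adds to the C6 carbonyl and its second carbon–zinc bond opens the epoxide at C8, giving the cyclopropanol F6 with the C9 hydroxyl. Mesylation of the secondary hydroxyl (MsCl, Et3N, −40 → 0 °C) gives the mesylate F7, which fragments in the same flask and comes back to the route at ketone 26.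

Step 4. Facial selectivity may be poor if catalyst and substrate bias are mismatched, and the borane may add to the terminal alkenes. The fallback is a substrate-directed reduction that sets out from ketone 8. HF·pyridine removes the silyl group to give the hydroxy ketone F8. Me4NBH(OAc)3, delivering hydride from the C4 α-hydroxyl, gives the 2β,4α-diol F9. Selective silylation of the less hindered C4 hydroxyl (tert-butyldimethylsilyl chloride, imidazole) comes back to the route at alcohol 9.

Further compounds
F1 | step 16 | C9 α-O-(imidazol-1-ylthiocarbonyl) derivative of 22 | CC(C)[Si](C(C)C)(C(C)C)O[C@@H]1C[C@@](O[Si](C)(C)C)(C(C)C)[C@@H]2[C@@]3(O[Si](CC)(CC)CC)C[C@@]3(C)[C@@H](OC(=S)n3ccnc3)C[C@]21C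
F2 | step 16 | ring-expanded C6 triethylsilyl ether with C8=C9 alkene (C6 epimers; C4 β-OTMS; C2 β-OTIPS) | CC(C)[Si](C(C)C)(C(C)C)O[C@@H]1C[C@@](O[Si](C)(C)C)(C(C)C)[C@@H]2C(O[Si](CC)(CC)CC)CC(C)=CC[C@]21C
F3 | step 16 | C4,C6-diol with C8=C9 alkene (C6 epimers; C2 β-OTIPS) | CC(C)[Si](C(C)C)(C(C)C)O[C@@H]1C[C@@](O)(C(C)C)[C@@H]2C(O)CC(C)=CC[C@]21C
F4 | step 12 | trans-hydrind-8-en-6-one (C8=C9 enone; C4 β-OH; C2 β-OTIPS) | CC(C)[Si](C(C)C)(C(C)C)O[C@@H]1C[C@@](O)(C(C)C)[C@@H]2C(=O)C(C)=CC[C@]21C
F5 | step 12 | 8α,9α-epoxy ketone | CC(C)[Si](C(C)C)(C(C)C)O[C@@H]1C[C@@](O)(C(C)C)[C@@H]2C(=O)[C@@]3(C)O[C@H]3C[C@]21C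
F6 | step 12 | cyclopropanol (C6 α-OH; C7 β; C8 α-methyl) with C9 α-OH | CC(C)[Si](C(C)C)(C(C)C)O[C@@H]1C[C@@](O)(C(C)C)[C@@H]2[C@]3(O)C[C@]3(C)[C@@H](O)C[C@]21C
F7 | step 12 | C9 α-mesylate of F6 | CC(C)[Si](C(C)C)(C(C)C)O[C@@H]1C[C@@](O)(C(C)C)[C@@H]2[C@]3(O)C[C@]3(C)[C@@H](OS(C)(=O)=O)C[C@]21C
F8 | step 4 | (2R,3R,4R)-2-allyl-3-(but-1-en-2-yl)-4-hydroxy-2-methylcyclopentan-1-one | O=C1C[C@@H](O)[C@H](C(=C)CC)[C@@]1(C)CC=C
F9 | step 4 | 2β,4α-diol (C1 β-methyl α-allyl; C5 β-butenyl) | O[C@@H]1C[C@@H](O)[C@H](C(=C)CC)[C@@]1(C)CC=C
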